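The target is disconnected at the C4–C4a bond of the chroman pyran ring (ring C). The key step exploits two features: C4 is a CH2 group adjacent to the only stereocentre, C3, and C4a is the ring A carbon ortho to O1. An achiral 2-arylallyl aryl ether that carries bromine at the future C4a, with the prenyl group and the dimethylchromene of ring B already in place, is hydroborated enantioselectively at its 1,1-disubstituted alkene (CuH, chiral bisphosphine), which sets C3; in the same flask the primary alkylboronate is coupled with the aryl bromide (intramolecular B-alkyl Suzuki–Miyaura), closing ring C without touching C3.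

Key step: step 10

Remarks on the chemistry:
- Isoflavan numbering is used (O1, C2, C3, C4, C4a to C8a). Ring A is the benzo ring of the chroman, ring C its pyran ring, and ring B the pendant aryl ring with the fused dimethylpyran. The target is (3R).
- Assumption: (R)-DTBM-SEGPHOS is written as the ligand enantiomer expected to give the (R)-boronate 14. If the sense of induction on this substrate is the opposite, (S)-DTBM-SEGPHOS is used.
- Small commercial reagents that only deliver a group are given with SMILES on the reagent lines and carry no number.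

Step 1
Reactants: 1 2,4-dihydroxyacetophenone
Product: 2 1-[2-hydroxy-4-(methoxymethoxy)phenyl]ethan-1-one
Conditions: MOMCl (1.1 equiv), K2CO3, acetone, 0 °C to rt
Reagents that add atoms: chloromethyl methyl ether (MOMCl), COCCl
Why: Williamson-type O-alkylation is selective for the 4-OH because the 2-OH is held in a hydrogen bond to the acetyl carbonyl and is far less nucleophilic.

Step 2
Reactants: 2 1-[2-hydroxy-4-(methoxymethoxy)phenyl]ethan-1-one
Product: 3 1-[4-(methoxymethoxy)-2-(2-methylbut-3-yn-2-yloxy)phenyl]ethan-1-one
Conditions: 3-chloro-3-methylbut-1-yne, K2CO3, KI (cat.), CuI (cat.), acetone, reflux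
Reagents that add atoms: 3-chloro-3-methylbut-1-yne, CC(C)(Cl)C#C
Why: Copper-catalysed propargylic etherification (through a copper acetylide that ionises at the tertiary carbon) alkylates the remaining phenol at a centre where simple SN2 substitution is impossible.

Step 3
Reactants: 3 1-[4-(methoxymethoxy)-2-(2-methylbut-3-yn-2-yloxy)phenyl]ethan-1-one
Product: 5 1-[5-(methoxymethoxy)-2,2-dimethyl-2H-chromen-8-yl]ethan-1-one, via allenylphenol 4 (not isolated)
Conditions: N,N-diethylaniline, 190 °C
Reagents that add atoms: none
Why: The thermal aromatic propargyl Claisen rearrangement can only go to the free ortho carbon (the other carries the acetyl group), and allenylphenol 4 then closes by 1,5-hydrogen shift and oxa-6π electrocyclisation to the 2,2-dimethyl-2H-chromene whose oxygen is the former 2-OH.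

Step 4
Reactants: 5 1-[5-(methoxymethoxy)-2,2-dimethyl-2H-chromen-8-yl]ethan-1-one
Product: 7 2-bromo-1-[5-(methoxymethoxy)-2,2-dimethyl-2H-chromen-8-yl]ethan-1-one, via silyl enol ether 6 (not isolated)
Conditions: LiN(SiMe3)2, Me3SiCl, THF, −78 °C; then NBS, −78 to 0 °C
Reagents that add atoms: N-bromosuccinimide (NBS), O=C1CCC(=O)N1Br
Why: α-Bromination of a ketone through its silyl enol ether should be chemoselective, because enol ether 6 is by far the most nucleophilic π-system and reacts with NBS at low temperature before the chromene double bond or the arene can.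

Step 5
Reactants: 8 4-bromoresorcinol (4-bromobenzene-1,3-diol)
Product: 9 2-bromo-5-(methoxymethoxy)phenol
Conditions: MOMCl (1.0 equiv), i-Pr2NEt, CH2Cl2, −10 °C to rt
Reagents that add atoms: chloromethyl methyl ether (MOMCl), COCCl
Why: Kinetically controlled mono-O-alkylation (Williamson type, amine base) should take the hydroxyl para to bromine, since the hydroxyl next to bromine is shielded and hydrogen-bonded to the halogen, and one equivalent of MOMCl limits double protection.

Step 6
Reactants: 9 2-bromo-5-(methoxymethoxy)phenol
Product: 10 2-bromo-4-iodo-5-(methoxymethoxy)phenol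
Conditions: NIS, MeCN, 0 °C to rt
Reagents that add atoms: N-iodosuccinimide (NIS), O=C1CCC(=O)N1I
Why: Electrophilic aromatic iodination goes para to the free hydroxyl (also ortho to OMOM), the other doubly activated position being squeezed between the two oxygen substituents.

Step 7
Reactants: 10 2-bromo-4-iodo-5-(methoxymethoxy)phenol
Product: 11 2-bromo-5-(methoxymethoxy)-4-(3-methylbut-2-en-1-yl)phenol
Conditions: tributyl(3-methylbut-2-en-1-yl)stannane, Pd(PPh3)4 (5 mol%), DMF, 80 °C
Reagents that add atoms: tributyl(3-methylbut-2-en-1-yl)stannane, CCCC[Sn](CCCC)(CCCC)CC=C(C)C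
Why: In this Stille coupling zerovalent palladium inserts into the C–I bond much faster than into the C–Br bond, and the prenyl group is reductively eliminated at its unsubstituted terminus, so the linear prenyl arene should form while bromine stays for the key step.

Step 8
Reactants: 7 2-bromo-1-[5-(methoxymethoxy)-2,2-dimethyl-2H-chromen-8-yl]ethan-1-one; 11 2-bromo-5-(methoxymethoxy)-4-(3-methylbut-2-en-1-yl)phenol
Product: 12 2-[2-bromo-5-(methoxymethoxy)-4-(3-methylbut-2-en-1-yl)phenoxy]-1-[5-(methoxymethoxy)-2,2-dimethyl-2H-chromen-8-yl]ethan-1-one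
Conditions: K2CO3, acetone, rt
Reagents that add atoms: none
Why: Williamson ether synthesis, in which the phenoxide of 11 displaces bromide from the reactive phenacyl bromide 7 by SN2 under mild carbonate conditions.

Step 9
Reactants: 12 2-[2-bromo-5-(methoxymethoxy)-4-(3-methylbut-2-en-1-yl)phenoxy]-1-[5-(methoxymethoxy)-2,2-dimethyl-2H-chromen-8-yl]ethan-1-one
Product: 13 8-{3-[2-bromo-5-(methoxymethoxy)-4-(3-methylbut-2-en-1-yl)phenoxy]prop-1-en-2-yl}-5-(methoxymethoxy)-2,2-dimethyl-2H-chromene
Conditions: Ph3PCH3Br, KOtBu, THF, 0 °C to rt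
Reagents that add atoms: methyltriphenylphosphonium bromide, C[P+](c1ccccc1)(c1ccccc1)c1ccccc1.[Br-]
Why: Wittig methylenation with the non-stabilised ylide converts the aryl ketone into the 1,1-disubstituted alkene, while the aryl bromide, the MOM ethers and the other alkenes are inert to the ylide.

Step 10
Reactants: 13 8-{3-[2-bromo-5-(methoxymethoxy)-4-(3-methylbut-2-en-1-yl)phenoxy]prop-1-en-2-yl}-5-(methoxymethoxy)-2,2-dimethyl-2H-chromene
Product: 15 (3R)-7-(methoxymethoxy)-3-[5-(methoxymethoxy)-2,2-dimethyl-2H-chromen-8-yl]-6-(3-methylbut-2-en-1-yl)chromane, via boronate 14 (not isolated)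
Conditions: CuCl (5 mol%), NaOtBu (10 mol%), (R)-DTBM-SEGPHOS (5.5 mol%), HBpin (1.5 equiv), THF, rt to 40 °C; then Pd(OAc)2 (5 mol%), RuPhos (10 mol%), 3 M aq. KOH, 70 °C, same flask
Reagents that add atoms: none
Why: The ligated CuH adds to the terminal 1,1-disubstituted alkene of 13 with copper on CH2, and σ-bond metathesis with HBpin releases boronate 14; after addition of Pd(OAc)2, RuPhos and aqueous KOH, zerovalent palladium inserts into the only C–Br bond, the hydroxide-activated primary alkylboronate transmetalates within the same molecule, and reductive elimination forms the C4–C4a bond. The closest known reaction types are the CuH-catalysed enantioselective anti-Markovnikov hydroboration of 1,1-disubstituted alkenes and the intramolecular B-alkyl Suzuki–Miyaura coupling. Ring C closes as a six-membered ring by C(sp3)–C(sp2) reductive elimination from a seven-membered oxapalladacycle, at the ring A carbon ortho to O1 that carried bromine. The stereocentre C3 is set in the hydrocupration, where the chiral bisphosphine on copper distinguishes the aryl from the aryloxymethyl substituent of the alkene; C3 lies β to boron and takes no part in the coupling, so its (R) configuration should pass unchanged into 15. The step needs chemoselectivity for the terminal alkene over the prenyl and chromene double bonds, which should follow from the much slower hydrocupration of the trisubstituted prenyl alkene and of the chromene double bond (flanked by the gem-dimethyl carbon and the peri OMOM group), and it needs copper on the terminal carbon, which also keeps the metal away from a β-aryloxy position so that no aryloxide can be eliminated. The site of ring closure is fixed by the single bromine, and the basic medium leaves the MOM ethers, the prenyl group and the chromene intact.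

Step 11
Reactants: 15 (3R)-7-(methoxymethoxy)-3-[5-(methoxymethoxy)-2,2-dimethyl-2H-chromen-8-yl]-6-(3-methylbut-2-en-1-yl)chromane
Product: 16 (3R)-3-(5-hydroxy-2,2-dimethyl-2H-chromen-8-yl)-6-(3-methylbut-2-en-1-yl)chroman-7-ol (CNP0332706.1)
Conditions: HCl (1.25 M in MeOH), THF, rt to 40 °C
Reagents that add atoms: none
Why: Acid-catalysed transacetalisation of the two MOM ethers in methanol should free both phenols at an acid strength and temperature low enough that the ortho-prenylphenol does not cyclise and the chromene does not add methanol, and C3, which carries no acidic hydrogen and no leaving group, keeps its configuration.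

Compound list
1 | 2,4-dihydroxyacetophenone | CC(=O)c1ccc(O)cc1O | starting material
2 | 1-[2-hydroxy-4-(methoxymethoxy)phenyl]ethan-1-one | CC(=O)c1ccc(OCOC)cc1O | intermediate
3 | 1-[4-(methoxymethoxy)-2-(2-methylbut-3-yn-2-yloxy)phenyl]ethan-1-one | CC(=O)c1ccc(OCOC)cc1OC(C)(C)C#C | intermediate
4 | 1-[2-hydroxy-4-(methoxymethoxy)-3-(3-methylbuta-1,2-dien-1-yl)phenyl]ethan-1-one (allenylphenol, not isolated) | CC(=O)c1ccc(OCOC)c(C=C=C(C)C)c1O | intermediate
5 | 1-[5-(methoxymethoxy)-2,2-dimethyl-2H-chromen-8-yl]ethan-1-one | CC(=O)c1ccc(OCOC)c2C=CC(C)(C)Oc12 | intermediate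
6 | 5-(methoxymethoxy)-2,2-dimethyl-8-[1-(trimethylsilyloxy)ethenyl]-2H-chromene (silyl enol ether, not isolated) | C=C(O[Si](C)(C)C)c1ccc(OCOC)c2C=CC(C)(C)Oc12 | intermediate
7 | 2-bromo-1-[5-(methoxymethoxy)-2,2-dimethyl-2H-chromen-8-yl]ethan-1-one | BrCC(=O)c1ccc(OCOC)c2C=CC(C)(C)Oc12 | intermediate
8 | 4-bromoresorcinol | Oc1ccc(Br)c(O)c1 | starting material
9 | 2-bromo-5-(methoxymethoxy)phenol | Oc1cc(OCOC)ccc1Br | intermediate
10 | 2-bromo-4-iodo-5-(methoxymethoxy)phenol | Oc1cc(OCOC)c(I)cc1Br | intermediate
11 | 2-bromo-5-(methoxymethoxy)-4-(3-methylbut-2-en-1-yl)phenol | Oc1cc(OCOC)c(CC=C(C)C)cc1Br | intermediate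
12 | 2-[2-bromo-5-(methoxymethoxy)-4-(3-methylbut-2-en-1-yl)phenoxy]-1-[5-(methoxymethoxy)-2,2-dimethyl-2H-chromen-8-yl]ethan-1-one | O=C(COc1cc(OCOC)c(CC=C(C)C)cc1Br)c1ccc(OCOC)c2C=CC(C)(C)Oc12 | intermediate
13 | 8-{3-[2-bromo-5-(methoxymethoxy)-4-(3-methylbut-2-en-1-yl)phenoxy]prop-1-en-2-yl}-5-(methoxymethoxy)-2,2-dimethyl-2H-chromene | C=C(COc1cc(OCOC)c(CC=C(C)C)cc1Br)c1ccc(OCOC)c2C=CC(C)(C)Oc12 | intermediate
14 | 2-{(2R)-3-[2-bromo-5-(methoxymethoxy)-4-(3-methylbut-2-en-1-yl)phenoxy]-2-[5-(methoxymethoxy)-2,2-dimethyl-2H-chromen-8-yl]propyl}-4,4,5,5-tetramethyl-1,3,2-dioxaborolane (not isolated) | CC1(C)OB(C[C@@H](COc2cc(OCOC)c(CC=C(C)C)cc2Br)c2ccc(OCOC)c3C=CC(C)(C)Oc23)OC1(C)C | intermediate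
15 | (3R)-7-(methoxymethoxy)-3-[5-(methoxymethoxy)-2,2-dimethyl-2H-chromen-8-yl]-6-(3-methylbut-2-en-1-yl)chromane | CC(C)=CCc1cc2c(cc1OCOC)OC[C@@H](c1ccc(OCOC)c3c1OC(C)(C)C=C3)C2 | intermediate
16 | (3R)-3-(5-hydroxy-2,2-dimethyl-2H-chromen-8-yl)-6-(3-methylbut-2-en-1-yl)chroman-7-ol | CC(C)=CCc1cc2c(cc1O)OC[C@@H](c1ccc(O)c3c1OC(C)(C)C=C3)C2 | target

Total step count: 11.
Longest linear sequence: 8 steps (steps 1 to 4, then 8 to 11); the ring A fragment 11 is made in 3 steps (5 to 7) and joins at step 8.

Steps most likely to fail

Step 10. The hydrocupration may discriminate poorly between the two faces of an alkene whose two substituents are both bulky, the chromene double bond may compete for CuH, or the pinacol boronate may transmetalate slowly and be lost by protodeboronation. The fallback sets out from 13 and gives up catalytic asymmetric induction for a racemic ring closure followed by resolution. Hydroboration with 9-BBN (THF, rt), which is highly selective for the terminal alkene, would give the racemic B-alkyl-9-borabicyclononane adduct F1. Without isolation, Pd(dppf)Cl2 and aqueous NaOH at 65 °C would close ring C by the classical B-alkyl Suzuki–Miyaura coupling to give the racemic bis-MOM isoflavan F2. Preparative chromatography on a chiral stationary phase would then separate 15 from its (S)-enantiomer F3, and the route is rejoined at 15.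

Step 4. Electrophilic bromine may attack the chromene double bond or the activated arene instead of the silyl enol ether, or the ketone may be brominated twice. The fallback sets out from 5 and replaces halogenation by oxygenation. The potassium enolate (KN(SiMe3)2, THF, −78 °C) would be oxidised with 2-(phenylsulfonyl)-3-phenyloxaziridine to the α-hydroxy ketone F4. Mitsunobu etherification of F4 with phenol 11 (PPh3, diisopropyl azodicarboxylate, THF, 0 °C) would then give aryloxy ketone 12, where the route is rejoined.

Step 11. During acetal solvolysis the acid may promote cyclisation of the prenyl group onto the freed neighbouring phenol or addition of methanol to the chromene double bond. The fallback sets out from 15 and avoids Brønsted acid by exchanging the protecting groups. Et3SiOTf with 2,2'-bipyridyl in CH2Cl2 at 0 °C would convert both aryl MOM ethers into triethylsilyl ethers, giving the bis(triethylsilyl) ether F5. Bu4NF in THF at 0 °C would then release 16.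

Further compounds
F1 | step 10 | racemic 9-{3-[2-bromo-5-(methoxymethoxy)-4-(3-methylbut-2-en-1-yl)phenoxy]-2-[5-(methoxymethoxy)-2,2-dimethyl-2H-chromen-8-yl]propyl}-9-borabicyclo[3.3.1]nonane | C(B1C2CCCC1CCC2)C(COc1cc(OCOC)c(CC=C(C)C)cc1Br)c1ccc(OCOC)c2C=CC(C)(C)Oc12
F2 | step 10 | racemic 7-(methoxymethoxy)-3-[5-(methoxymethoxy)-2,2-dimethyl-2H-chromen-8-yl]-6-(3-methylbut-2-en-1-yl)chromane | CC(C)=CCc1cc2c(cc1OCOC)OCC(c1ccc(OCOC)c3c1OC(C)(C)C=C3)C2
F3 | step 10 | (3S)-7-(methoxymethoxy)-3-[5-(methoxymethoxy)-2,2-dimethyl-2H-chromen-8-yl]-6-(3-methylbut-2-en-1-yl)chromane | CC(C)=CCc1cc2c(cc1OCOC)OC[C@H](c1ccc(OCOC)c3c1OC(C)(C)C=C3)C2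
F4 | step 4 | 2-hydroxy-1-[5-(methoxymethoxy)-2,2-dimethyl-2H-chromen-8-yl]ethan-1-one | OCC(=O)c1ccc(OCOC)c2C=CC(C)(C)Oc12
F5 | step 11 | (3R)-3-[2,2-dimethyl-5-(triethylsilyloxy)-2H-chromen-8-yl]-6-(3-methylbut-2-en-1-yl)-7-(triethylsilyloxy)chromane | CC(C)=CCc1cc2c(cc1O[Si](CC)(CC)CC)OC[C@@H](c1ccc(O[Si](CC)(CC)CC)c3c1OC(C)(C)C=C3)C2
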